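**Retrosynthetic overview**

1. Target ⇒ Wittig at C9'=C10' (carotenoid numbering) of a C27 polyenynal with the acyl ylide Ph3P=C(Me)COMe; C27 aldehyde ⇒ two-carbon acetal ylide + C25 aldehyde ⇒ Wittig at C11=C12 of the ring-bearing C15 acetylenic phosphonium salt with the symmetrical C10 trienedial.
2. The only ring (the 3-hydroxy-7,8-didehydro-β end group) ⇐ proton-initiated C1–C6 cation–olefin closure of an open-chain ψ-type C15 dienyne, the way carotenoid β-cyclases close a ψ end group, run directly on the open-chain phosphonium salt in the flask where the salt is made.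
3. The 3-hydroxyl, which nature adds after cyclisation, is instead carried through the closure; it is the only stereocentre and comes from (S)-epichlorohydrin.
4. Open-chain C15 diol ⇐ Sonogashira of an (E)-alkenyl iodide with (E)-3-methylpent-2-en-4-yn-1-ol; iodide ⇐ carboalumination/iodination of an enynol made by opening (S)-epichlorohydrin first with isopropenyl Grignard, then with acetylide.
5. Ring order: one ring, closed in step 5; all later steps are chain extension.

Assumption: the all-E isomer written in the SMILES is the target; minor Z isomers from the olefinations are removed by thermal equilibration and crystallisation or chromatography. The target corresponds to the C31 acetylenic apocarotenoid known as triophaxanthin.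

**Route**

Step 1
Reactants: 1 (S)-epichlorohydrin; 2 isopropenylmagnesium bromide
Product: 3 (S)-1-chloro-4-methylpent-4-en-2-ol
Conditions: CuI (10 mol %), THF, −40 → −20 °C, 2 h; cold 1 M HCl
Reagents that add atoms: isopropenylmagnesium bromide 2, CC(=C)[Mg]Br
Why: Copper-catalysed Grignard opening of the epoxide at its unsubstituted carbon (SN2, faster than displacement of chloride at low temperature) touches no bond at the stereocentre, so the (S) centre of 1 is carried into 3 unchanged.

Step 2
Reactants: 3 (S)-1-chloro-4-methylpent-4-en-2-ol; 4 lithium acetylide–ethylenediamine complex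
Product: 6 (S)-6-methylhept-6-en-1-yn-4-ol, via epoxide 5 (not isolated)
Conditions: LiC≡CH·H2NCH2CH2NH2 (3 equiv), DMSO, 0 °C → rt, 12 h; H2O
Reagents that add atoms: lithium acetylide–ethylenediamine complex 4, [Li+].[C-]#C.NCCN
Why: The first equivalent of acetylide deprotonates 3, which closes to epoxide 5 by intramolecular Williamson displacement of chloride, and acetylide then opens 5 at the terminal CH2 (SN2 epoxide opening), so the carbinol carbon keeps its configuration while the second, different arm is attached.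

Step 3
Reactants: 6 (S)-6-methylhept-6-en-1-yn-4-ol; 7 trimethylaluminium; 8 iodine
Product: 10 (S,E)-1-iodo-2,6-dimethylhepta-1,6-dien-4-ol, via alkenylalane 9 (not isolated)
Conditions: Me3Al (3 equiv), Cp2ZrCl2 (0.25 equiv), CH2Cl2, 0 °C → rt, 16 h; then I2 (1.2 equiv), THF, −30 → 0 °C; H2O
Reagents that add atoms: trimethylaluminium 7, C[Al](C)C; iodine 8, II
Why: Negishi zirconium-catalysed carboalumination adds Me–Al syn across the terminal alkyne with methyl on the internal carbon, and iodinolysis of the alkenyl carbon–aluminium bond with retention gives the (E)-iodide, while the 1,1-disubstituted alkene is inert and the carbinol (held as its aluminium alkoxide) is unaffected.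

Step 4
Reactants: 10 (S,E)-1-iodo-2,6-dimethylhepta-1,6-dien-4-ol; 11 (E)-3-methylpent-2-en-4-yn-1-ol
Product: 12 (2E,6E,9S)-3,7,11-trimethyldodeca-2,6,11-trien-4-yne-1,9-diol
Conditions: Pd(PPh3)4 (3 mol %), CuI (6 mol %), i-Pr2NH (3 equiv), THF, rt, 4 h, degassed
Reagents that add atoms: (E)-3-methylpent-2-en-4-yn-1-ol 11, C#C/C(C)=C/CO
Why: Sonogashira coupling (zerovalent palladium with CuI) of an alkenyl iodide with a terminal alkyne retains both alkene geometries and tolerates free hydroxyls, giving the complete open-chain C15 skeleton.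

Step 5
Reactants: 12 (2E,6E,9S)-3,7,11-trimethyldodeca-2,6,11-trien-4-yne-1,9-diol; 13 triphenylphosphine; 14 trifluoromethanesulfonic acid
Product: 16 [(2E)-5-[(4R)-4-hydroxy-2,6,6-trimethylcyclohex-1-en-1-yl]-3-methylpent-2-en-4-yn-1-yl]triphenylphosphonium trifluoromethanesulfonate, via open-chain phosphonium triflate 15 (not isolated)
Conditions: Ph3P (1.05 equiv), CF3SO3H (1.0 equiv), CH2Cl2, 0 °C → rt, 12 h; then CF3SO3H (6 equiv), −78 → −40 °C, 1 h; ice-water, CH2Cl2 extraction
Reagents that add atoms: triphenylphosphine 13, c1ccc(cc1)P(c1ccccc1)c1ccccc1; trifluoromethanesulfonic acid 14 (triflate counter-ion), OS(=O)(=O)C(F)(F)F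
Why: Proposed new method: stage one is the usual acid-mediated conversion of a primary allylic alcohol into its triphenylphosphonium salt (the non-allylic carbinol does not ionise), and excess CF3SO3H then protonates the isolated 1,1-disubstituted alkene (Markovnikov) to the tertiary cation at the future C1, which is taken 6-endo by C6 of the enyne alkene to give the tertiary ring cation at C5 that loses H6 to the tetrasubstituted conjugated enyne; the phosphonium charge keeps protons off the dienyne, the protonated hydroxyl cannot drive a retro-Prins loss of isobutene, triflate cannot trap the cation, and no bond to the carbinol carbon is made or broken, so its configuration is kept (descriptor R in the ring); the closest known reactions are the H2SO4 cyclisation of pseudoionone to β-ionone (cation–olefin cyclisation with an acceptor-conjugated terminating alkene) and superacid cyclisations of hydroxy polyenes.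

Step 6
Reactants: 16 the cyclic C15 phosphonium triflate; 17 (2E,4E,6E)-2,7-dimethylocta-2,4,6-trienedial
Product: 19 (2E,4E,6E,8E,10E)-13-[(4R)-4-hydroxy-2,6,6-trimethylcyclohex-1-en-1-yl]-2,7,11-trimethyltrideca-2,4,6,8,10-pentaen-12-ynal, via phosphorus ylide 18 (not isolated)
Conditions: 17 (3 equiv), NaOMe (1.1 equiv), CH2Cl2/MeOH, 0 °C → rt, 3 h; then heptane, 90 °C, 2 h; crystallise
Reagents that add atoms: (2E,4E,6E)-2,7-dimethylocta-2,4,6-trienedial 17, O=C/C(C)=C/C=C/C=C(C)/C=O
Why: Wittig olefination of the semi-stabilised allylic ylide 18 with one formyl group of the symmetrical dialdehyde used in excess (the remaining CHO is less electrophilic once conjugation is extended) tolerates the free hydroxyl, and the hindered 11Z isomer is converted thermally into 11E, with C3 untouched.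

Step 7
Reactants: 19 the C25 aldehyde; 20 tributyl(1,3-dioxolan-2-ylmethyl)phosphonium bromide
Product: 23 (2E,4E,6E,8E,10E,12E)-15-[(4R)-4-hydroxy-2,6,6-trimethylcyclohex-1-en-1-yl]-4,9,13-trimethylpentadeca-2,4,6,8,10,12-hexaen-14-ynal, via acetal ylide 21 (not isolated), via dioxolane acetal 22 (not isolated)
Conditions: 20 (1.5 equiv), NaH (1.5 equiv), 18-crown-6 (5 mol %), THF, rt, 1 h; 19, 0 °C → rt; then 1 M HCl (cat.), THF/H2O, rt, 30 min
Reagents that add atoms: tributyl(1,3-dioxolan-2-ylmethyl)phosphonium bromide 20, [Br-].CCCC[P+](CCCC)(CCCC)CC1OCCO1; water, O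
Why: Wittig two-carbon homologation with the acetal-masked formylmethylene ylide 21 is E-selective and cannot homologate twice because the new aldehyde stays masked, and the mild acid hydrolysis of the conjugated dioxolane also equilibrates residual 11'Z enal to E.

Step 8
Reactants: 23 the C27 aldehyde; 24 3-(triphenylphosphoranylidene)butan-2-one
Product: 25 (3E,5E,7E,9E,11E,13E,15E)-18-[(4R)-4-hydroxy-2,6,6-trimethylcyclohex-1-en-1-yl]-3,7,12,16-tetramethyloctadeca-3,5,7,9,11,13,15-heptaen-17-yn-2-one (target)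
Conditions: 24 (3 equiv), toluene, 80 °C, 12 h, Ar, dark; crystallise (all-E)
Reagents that add atoms: 3-(triphenylphosphoranylidene)butan-2-one 24, CC(=O)C(C)=P(c1ccccc1)(c1ccccc1)c1ccccc1
Why: Wittig olefination with a stabilised α-methyl acyl ylide under neutral conditions gives the (E)-trisubstituted enone at the unhindered enal and leaves the hydroxyl, the alkyne and the polyene untouched.

**Compound list**

1 | (S)-epichlorohydrin | ClC[C@@H]1CO1 | starting material
2 | isopropenylmagnesium bromide | CC(=C)[Mg]Br | starting material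
3 | (S)-1-chloro-4-methylpent-4-en-2-ol | ClC[C@@H](O)CC(C)=C | intermediate
4 | lithium acetylide–ethylenediamine complex | [Li+].[C-]#C.NCCN | starting material
5 | (S)-2-(2-methylprop-2-en-1-yl)oxirane | C1O[C@H]1CC(C)=C | intermediate
6 | (S)-6-methylhept-6-en-1-yn-4-ol | C#CC[C@@H](O)CC(C)=C | intermediate
7 | trimethylaluminium | C[Al](C)C | starting material
8 | iodine | II | starting material
9 | (E)-alkenyldimethylalane of 6, as its O-dimethylaluminium alkoxide | C[Al](C)/C=C(C)/C[C@@H](O[Al](C)C)CC(C)=C | intermediate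
10 | (S,E)-1-iodo-2,6-dimethylhepta-1,6-dien-4-ol | I/C=C(C)/C[C@@H](O)CC(C)=C | intermediate
11 | (E)-3-methylpent-2-en-4-yn-1-ol | C#C/C(C)=C/CO | starting material
12 | (2E,6E,9S)-3,7,11-trimethyldodeca-2,6,11-trien-4-yne-1,9-diol | OC/C=C(C)/C#C/C=C(C)/C[C@@H](O)CC(C)=C | intermediate
13 | triphenylphosphine | c1ccc(cc1)P(c1ccccc1)c1ccccc1 | starting material
14 | trifluoromethanesulfonic acid | OS(=O)(=O)C(F)(F)F | starting material
15 | [(2E,6E,9S)-9-hydroxy-3,7,11-trimethyldodeca-2,6,11-trien-4-yn-1-yl]triphenylphosphonium trifluoromethanesulfonate | [O-]S(=O)(=O)C(F)(F)F.c1ccccc1[P+](c1ccccc1)(c1ccccc1)C/C=C(C)/C#C/C=C(C)/C[C@@H](O)CC(C)=C | intermediate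
16 | [(2E)-5-[(4R)-4-hydroxy-2,6,6-trimethylcyclohex-1-en-1-yl]-3-methylpent-2-en-4-yn-1-yl]triphenylphosphonium trifluoromethanesulfonate | [O-]S(=O)(=O)C(F)(F)F.c1ccccc1[P+](c1ccccc1)(c1ccccc1)C/C=C(C)/C#CC1=C(C)C[C@@H](O)CC1(C)C | intermediate
17 | (2E,4E,6E)-2,7-dimethylocta-2,4,6-trienedial | O=C/C(C)=C/C=C/C=C(C)/C=O | starting material
18 | [(2E)-5-[(4R)-4-hydroxy-2,6,6-trimethylcyclohex-1-en-1-yl]-3-methylpent-2-en-4-yn-1-ylidene]triphenylphosphorane | c1ccccc1P(c1ccccc1)(c1ccccc1)=C/C=C(C)/C#CC1=C(C)C[C@@H](O)CC1(C)C | intermediate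
19 | (2E,4E,6E,8E,10E)-13-[(4R)-4-hydroxy-2,6,6-trimethylcyclohex-1-en-1-yl]-2,7,11-trimethyltrideca-2,4,6,8,10-pentaen-12-ynal | O=C/C(C)=C/C=C/C=C(C)/C=C/C=C(\C)C#CC1=C(C)C[C@@H](O)CC1(C)C | intermediate
20 | tributyl(1,3-dioxolan-2-ylmethyl)phosphonium bromide | [Br-].CCCC[P+](CCCC)(CCCC)CC1OCCO1 | starting material
21 | tributyl(1,3-dioxolan-2-ylmethylidene)phosphorane | CCCCP(CCCC)(CCCC)=CC1OCCO1 | intermediate
22 | 2-[(1E,3E,5E,7E,9E,11E)-14-[(4R)-4-hydroxy-2,6,6-trimethylcyclohex-1-en-1-yl]-3,8,12-trimethyltetradeca-1,3,5,7,9,11-hexaen-13-yn-1-yl]-1,3-dioxolane | O1CCOC1/C=C/C(C)=C/C=C/C=C(C)/C=C/C=C(\C)C#CC2=C(C)C[C@@H](O)CC2(C)C | intermediate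
23 | (2E,4E,6E,8E,10E,12E)-15-[(4R)-4-hydroxy-2,6,6-trimethylcyclohex-1-en-1-yl]-4,9,13-trimethylpentadeca-2,4,6,8,10,12-hexaen-14-ynal | O=C/C=C/C(C)=C/C=C/C=C(C)/C=C/C=C(\C)C#CC1=C(C)C[C@@H](O)CC1(C)C | intermediate
24 | 3-(triphenylphosphoranylidene)butan-2-one | CC(=O)C(C)=P(c1ccccc1)(c1ccccc1)c1ccccc1 | starting material
25 | (3E,5E,7E,9E,11E,13E,15E)-18-[(4R)-4-hydroxy-2,6,6-trimethylcyclohex-1-en-1-yl]-3,7,12,16-tetramethyloctadeca-3,5,7,9,11,13,15-heptaen-17-yn-2-one | CC(=O)/C(C)=C/C=C/C(C)=C/C=C/C=C(C)/C=C/C=C(\C)C#CC1=C(C)C[C@@H](O)CC1(C)C | target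

**Step count and risks**

Total step count: 8. Longest linear sequence: 8 steps (1 → 25); every other input is purchased. No protecting groups are used.

Steps most likely to fail:

Step 5 (ring closure on the phosphonium salt). Possible failures are 5-exo closure to a propargylic cation, protonation or hydration of the enyne in the superacid, and loss of the 3-hydroxyl if the non-conjugated ring alkene forms. The fallback sets out from 12 and comes back at 16. MnO2 (CH2Cl2, rt) oxidises only the primary allylic alcohol of 12 to the dienynal (2E,6E,9S)-9-hydroxy-3,7,11-trimethyldodeca-2,6,11-trien-4-ynal F1. F1 is a true pseudoionone-type substrate, in which the carbonyl oxygen takes the proton and shields the dienyne. It is cyclised with CF3SO3H in CH2Cl2 at −40 °C to (2E)-5-[(4R)-4-hydroxy-2,6,6-trimethylcyclohex-1-en-1-yl]-3-methylpent-2-en-4-ynal F2. NaBH4 (MeOH, 0 °C) reduces F2 to (2E)-5-[(4R)-4-hydroxy-2,6,6-trimethylcyclohex-1-en-1-yl]-3-methylpent-2-en-4-yn-1-ol F3, and Ph3P/CF3SO3H (first stage of step 5 only) converts F3 into 16.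

Step 6 (mono-olefination of the dialdehyde). Possible failures are double condensation and difficult Z/E mixtures that waste the C15 salt. The fallback sets out from 17 (with 20) and comes back at 22. Dialdehyde 17 (3 equiv) is treated with ylide 21 (from 20 and NaH) and worked up without acid to give the mono-acetal (2E,4E,6E,8E)-9-(1,3-dioxolan-2-yl)-2,7-dimethylnona-2,4,6,8-tetraenal F4, which has a single free aldehyde. Wittig reaction of salt 16 with F4 (1:1, NaOMe, CH2Cl2/MeOH) gives 22 directly, and the hydrolysis half of step 7 then gives 23; aldehyde 19 is bypassed.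

Step 8 (α-methyl acyl ylide on a long polyenal). The ylide is sluggish, and prolonged heating may scramble the polyene geometry. The fallback sets out from 23 and comes back at 25. Horner–Wadsworth–Emmons reaction of 23 with diethyl [1-(methoxy(methyl)amino)-1-oxopropan-2-yl]phosphonate (LiCl, DBU, MeCN, rt) gives the Weinreb amide (2E,4E,6E,8E,10E,12E,14E)-17-[(4R)-4-hydroxy-2,6,6-trimethylcyclohex-1-en-1-yl]-N-methoxy-N,2,6,11,15-pentamethylheptadeca-2,4,6,8,10,12,14-heptaen-16-ynamide F5. MeMgBr (3 equiv, THF, −20 °C) converts F5 into methyl ketone 25.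

**Further compounds**

F1 | step 5 | (2E,6E,9S)-9-hydroxy-3,7,11-trimethyldodeca-2,6,11-trien-4-ynal | O=C/C=C(C)/C#C/C=C(C)/C[C@@H](O)CC(C)=C
F2 | step 5 | (2E)-5-[(4R)-4-hydroxy-2,6,6-trimethylcyclohex-1-en-1-yl]-3-methylpent-2-en-4-ynal | O=C/C=C(C)/C#CC1=C(C)C[C@@H](O)CC1(C)C
F3 | step 5 | (2E)-5-[(4R)-4-hydroxy-2,6,6-trimethylcyclohex-1-en-1-yl]-3-methylpent-2-en-4-yn-1-ol | OC/C=C(C)/C#CC1=C(C)C[C@@H](O)CC1(C)C
F4 | step 6 | (2E,4E,6E,8E)-9-(1,3-dioxolan-2-yl)-2,7-dimethylnona-2,4,6,8-tetraenal | O=C/C(C)=C/C=C/C=C(C)/C=C/C1OCCO1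
F5 | step 8 | (2E,4E,6E,8E,10E,12E,14E)-17-[(4R)-4-hydroxy-2,6,6-trimethylcyclohex-1-en-1-yl]-N-methoxy-N,2,6,11,15-pentamethylheptadeca-2,4,6,8,10,12,14-heptaen-16-ynamide | CON(C)C(=O)/C(C)=C/C=C/C(C)=C/C=C/C=C(C)/C=C/C=C(\C)C#CC1=C(C)C[C@@H](O)CC1(C)C
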